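Ring A of the flavan (C4a, C5–C8, C8a) is built last and from scratch by cutting C5–C6, C7–C8 and C4a–C5. The feature exploited is its pentasubstituted, 1,3,5-trioxygenated pattern, in which the C6 prenyl group sits between O5 and O7 and C8 is the only CH. The triple bond of a prenyl-bearing siloxyalkyne supplies C6 and C7 together, so the substituent order follows from connectivity. In one operation a Wolff rearrangement, ketene–alkyne [2+2] cycloaddition, 4π opening and 6π closure convert an enantiopure 6-(diazoacetyl)-2-(4-methoxyphenyl)-3,4-dihydro-2H-pyran, which already carries O1, C2 (S), C3 and C4, into the C5 phenol of ring A.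

Key step: step 9

Remark: C2 of the target is S (priorities O1 > anisyl carbon > C3 > H) and ring A carries hydrogen at C8; flavan numbering is used throughout, also for the carbons of the precursors.

Step 1
Reactants: 1 anisole; 2 glutaric anhydride
Product: 3 5-(4-methoxyphenyl)-5-oxopentanoic acid
Conditions: AlCl3 (2.5 equiv), CH2Cl2, 0 °C to rt; aq. HCl quench
Reagents that add atoms: none
Why: Friedel–Crafts acylation, in which the AlCl3-activated anhydride is opened by the para carbon of the methoxy-activated ring and the deactivated keto acid does not react a second time.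

Step 2
Reactants: 3 5-(4-methoxyphenyl)-5-oxopentanoic acid
Product: 4 (5S)-5-hydroxy-5-(4-methoxyphenyl)pentanoic acid
Conditions: RuCl[(S,S)-TsDPEN](p-cymene) (1 mol%), HCO2H/Et3N (5:2), 40 °C
Reagents that add atoms: none
Why: Noyori–Ikariya asymmetric transfer hydrogenation of an aryl alkyl ketone; the (S,S)-diamine ligand and the arene–aryl CH/π contact in the six-membered hydride-transfer transition state select the carbonyl face that gives the S carbinol (the future C2), and the carboxylic acid is tolerated in the buffered formate medium.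

Step 3
Reactants: 4 (5S)-5-hydroxy-5-(4-methoxyphenyl)pentanoic acid
Product: 5 (6S)-6-(4-methoxyphenyl)tetrahydro-2H-pyran-2-one
Conditions: EDC·HCl (1.2 equiv), DMAP (cat.), CH2Cl2 (dilute), 0 °C to rt
Reagents that add atoms: none
Why: Steglich-type lactonisation, in which the carbodiimide activates the acid and the hydroxyl closes the six-membered ring at the acyl carbon under non-acidic conditions, so the C–O bond at the p-methoxybenzylic stereocentre is never broken and S is kept.

Step 4
Reactants: 5 (6S)-6-(4-methoxyphenyl)tetrahydro-2H-pyran-2-one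
Product: 6 (2S)-2-(4-methoxyphenyl)-3,4-dihydro-2H-pyran-6-yl diphenyl phosphate
Conditions: (PhO)2P(O)Cl, HMPA, THF, −78 °C; KN(SiMe3)2 added last
Reagents that add atoms: diphenyl chlorophosphate, O=P(Cl)(Oc1ccccc1)Oc1ccccc1
Why: Enolate O-phosphorylation, in which the potassium enolate of the lactone is generated in the presence of the chlorophosphate, so that it cannot self-condense, and is trapped on oxygen to give the cyclic ketene acetal phosphate as a stable surrogate of an enol triflate.

Step 5
Reactants: 6 (2S)-2-(4-methoxyphenyl)-3,4-dihydro-2H-pyran-6-yl diphenyl phosphate; 7 tributyl(1-ethoxyvinyl)stannane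
Product: 9 1-[(2S)-2-(4-methoxyphenyl)-3,4-dihydro-2H-pyran-6-yl]ethanone, via ethoxyvinyl diene 8 (not isolated)
Conditions: 7 (1.2 equiv), Pd(PPh3)4 (5 mol%), LiCl, THF, 65 °C; then 0.5 M aq. HCl, THF, 0 °C
Reagents that add atoms: water, O
Why: Stille coupling (oxidative addition of zerovalent palladium into the enol C–O bond of the phosphate, chloride-assisted transmetallation, reductive elimination) followed by enol ether hydrolysis, which should be selective because the terminal CH2 of the acyclic ethoxyvinyl group is protonated fastest and the ring enol ether of the product is deactivated by conjugation to the new carbonyl.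

Step 6
Reactants: 9 1-[(2S)-2-(4-methoxyphenyl)-3,4-dihydro-2H-pyran-6-yl]ethanone
Product: 11 2-diazo-1-[(2S)-2-(4-methoxyphenyl)-3,4-dihydro-2H-pyran-6-yl]ethanone, via trifluoroacetyl diketone 10 (not isolated)
Conditions: LiN(SiMe3)2, THF, −78 °C; CF3CO2CH2CF3; aq. HCl work-up; then 4-AcNHC6H4SO2N3, Et3N, H2O (1 equiv), MeCN, rt
Reagents that add atoms: 4-acetamidobenzenesulfonyl azide, CC(=O)Nc1ccc(cc1)S(=O)(=O)N=[N+]=[N-]
Why: Detrifluoroacetylative Regitz diazo transfer, in which Claisen trifluoroacetylation of the kinetic methyl enolate makes the α-carbon acidic enough to accept the diazo group from the sulfonyl azide and the trifluoroacetyl group is then lost by retro-Claisen cleavage with water, a sequence that avoids diazomethane and its dipolar addition to the enone.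

Step 7
Reactants: 12 prenyl bromide (1-bromo-3-methylbut-2-ene); 13 ethynylmagnesium bromide
Product: 14 5-methylhex-4-en-1-yne
Conditions: 13 (1.5 equiv), CuCl (5 mol%), THF, 0 to 40 °C; fractional distillation
Reagents that add atoms: none
Why: Copper-catalysed coupling of an alkynyl Grignard reagent with a primary allylic bromide, which should proceed by substitution at the unhindered CH2 terminus (SN2 sense) to give the linear skipped enyne, the excess of 13 suppressing double alkylation.

Step 8
Reactants: 14 5-methylhex-4-en-1-yne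
Product: 16 triisopropyl[(5-methylhex-4-en-1-yn-1-yl)oxy]silane, via lithium ynolate 15 (not isolated)
Conditions: LiN(SiMe3)2 (2.2 equiv), THF, −78 °C; t-BuOOH (1.0 equiv, in decane), −78 to 0 °C; then iPr3SiOTf (1.1 equiv), −78 to 0 °C; aqueous work-up
Reagents that add atoms: tert-butyl hydroperoxide, CC(C)(C)OO; triisopropylsilyl trifluoromethanesulfonate, CC(C)[Si](OS(=O)(=O)C(F)(F)F)(C(C)C)C(C)C
Why: Acetylide oxidation followed by O-silylation, in which the lithium acetylide attacks the electrophilic oxygen of lithium tert-butyl peroxide to give the ynolate and the bulky silyl triflate silylates this ambident anion on oxygen, while prior removal of the terminal C–H protects the doubly activated CH2 from deprotonation at low temperature.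

Step 9
Reactants: 11 2-diazo-1-[(2S)-2-(4-methoxyphenyl)-3,4-dihydro-2H-pyran-6-yl]ethanone; 16 triisopropyl[(5-methylhex-4-en-1-yn-1-yl)oxy]silane
Product: 21 (2S)-2-(4-methoxyphenyl)-6-(3-methylbut-2-enyl)-7-(triisopropylsilyloxy)chroman-5-ol, via vinylketene 17 (not isolated), via cyclobutenone 18 (not isolated), via dienylketene 19 (not isolated), via cyclohexadienone 20 (not isolated)
Conditions: 16 (1.5 equiv), ClCH2CH2Cl (degassed), hν (≥300 nm, Pyrex-filtered medium-pressure mercury lamp), rt; then 80 °C
Reagents that add atoms: none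
Why: Irradiation of 11 releases N2 and the dihydropyranyl group migrates (Wolff rearrangement) to give vinylketene 17, which takes up the polarised siloxyalkyne in a [2+2] cycloaddition in which the alkyne carbon carrying the prenyl chain bonds to the ketene C=O carbon (C5–C6) and the oxygenated alkyne carbon bonds to the ketene CH (C7–C8), giving cyclobutenone 18. Warming to 80 °C cleaves the C(=O)–CH bond of 18 in a conrotatory four-electron ring opening, the resulting dienylketene 19 closes ring A by a disrotatory six-electron electrocyclisation that links the ketene carbon to C5 of the dihydropyran (C4a–C5), and dienone 20 enolises to phenol 21. The closest known reaction type is the Danheiser benzannulation of vinylketenes generated from α-diazo ketones with siloxyalkynes. No stereocentre is formed in the product, since the sp3 carbons of 18 and 20 become aromatic, and C2, set in step 2, lies outside every bond-forming event and is kept. Two selectivities are required, namely the orientation of the [2+2] union, which must place the prenyl-bearing carbon next to the future C5 hydroxyl, and preference of the ketene for the ynol ether over the prenyl alkene; both follow from the substrate, because the alkyne carbon remote from oxygen is the nucleophilic terminus that attacks the electrophilic ketene carbonyl carbon, and a siloxyalkyne is far more nucleophilic than a trisubstituted alkene. Light of 300 nm or longer should excite the diazo ketone but not the anisyl ring, and the excess of 16 should keep the new phenol from being acylated by the ketene.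

Step 10
Reactants: 21 (2S)-2-(4-methoxyphenyl)-6-(3-methylbut-2-enyl)-7-(triisopropylsilyloxy)chroman-5-ol
Product: 23 (2S)-5,7-dimethoxy-2-(4-methoxyphenyl)-6-(3-methylbut-2-enyl)chroman, via chromandiol 22 (not isolated)
Conditions: Bu4NF (1.1 equiv), THF, 0 °C; then K2CO3 (4 equiv), MeI (6 equiv), DMF, rt
Reagents that add atoms: iodomethane, CI
Why: Fluoride cleavage of the aryl silyl ether followed in the same flask by Williamson methylation of both phenoxides (O5 and O7), which avoids isolating the oxidation- and acid-sensitive ortho-prenyl resorcinol and leaves C2 and the prenyl alkene untouched.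

Compound list
1 | anisole | COc1ccccc1 | starting material
2 | glutaric anhydride | O=C1CCCC(=O)O1 | starting material
3 | 5-(4-methoxyphenyl)-5-oxopentanoic acid | COc1ccc(cc1)C(=O)CCCC(=O)O | intermediate
4 | (5S)-5-hydroxy-5-(4-methoxyphenyl)pentanoic acid | COc1ccc([C@@H](O)CCCC(=O)O)cc1 | intermediate
5 | (6S)-6-(4-methoxyphenyl)tetrahydro-2H-pyran-2-one | COc1ccc([C@@H]2CCCC(=O)O2)cc1 | intermediate
6 | (2S)-2-(4-methoxyphenyl)-3,4-dihydro-2H-pyran-6-yl diphenyl phosphate | COc1ccc([C@@H]2CCC=C(OP(=O)(Oc3ccccc3)Oc3ccccc3)O2)cc1 | intermediate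
7 | tributyl(1-ethoxyvinyl)stannane | CCCC[Sn](CCCC)(CCCC)C(=C)OCC | starting material
8 | (2S)-6-(1-ethoxyvinyl)-2-(4-methoxyphenyl)-3,4-dihydro-2H-pyran | COc1ccc([C@@H]2CCC=C(C(=C)OCC)O2)cc1 | intermediate
9 | 1-[(2S)-2-(4-methoxyphenyl)-3,4-dihydro-2H-pyran-6-yl]ethanone | COc1ccc([C@@H]2CCC=C(C(C)=O)O2)cc1 | intermediate
10 | 4,4,4-trifluoro-1-[(2S)-2-(4-methoxyphenyl)-3,4-dihydro-2H-pyran-6-yl]butane-1,3-dione | COc1ccc([C@@H]2CCC=C(C(=O)CC(=O)C(F)(F)F)O2)cc1 | intermediate
11 | 2-diazo-1-[(2S)-2-(4-methoxyphenyl)-3,4-dihydro-2H-pyran-6-yl]ethanone | COc1ccc([C@@H]2CCC=C(C(=O)C=[N+]=[N-])O2)cc1 | intermediate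
12 | prenyl bromide (1-bromo-3-methylbut-2-ene) | CC(C)=CCBr | starting material
13 | ethynylmagnesium bromide | C#C[Mg]Br | starting material
14 | 5-methylhex-4-en-1-yne | C#CCC=C(C)C | intermediate
15 | lithium 5-methylhex-4-en-1-yn-1-olate | [Li+].[O-]C#CCC=C(C)C | intermediate
16 | triisopropyl[(5-methylhex-4-en-1-yn-1-yl)oxy]silane | CC(C)=CCC#CO[Si](C(C)C)(C(C)C)C(C)C | intermediate
17 | 2-[(2S)-2-(4-methoxyphenyl)-3,4-dihydro-2H-pyran-6-yl]ethenone | COc1ccc([C@@H]2CCC=C(C=C=O)O2)cc1 | intermediate
18 | 4-[(2S)-2-(4-methoxyphenyl)-3,4-dihydro-2H-pyran-6-yl]-2-(3-methylbut-2-enyl)-3-(triisopropylsilyloxy)cyclobut-2-en-1-one (either configuration at the ring CH) | COc1ccc([C@@H]2CCC=C(C3C(=O)C(CC=C(C)C)=C3O[Si](C(C)C)(C(C)C)C(C)C)O2)cc1 | intermediate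
19 | (3E)-4-[(2S)-2-(4-methoxyphenyl)-3,4-dihydro-2H-pyran-6-yl]-2-(3-methylbut-2-enyl)-3-(triisopropylsilyloxy)buta-1,3-dien-1-one | COc1ccc([C@@H]2CCC=C(/C=C(/O[Si](C(C)C)(C(C)C)C(C)C)C(CC=C(C)C)=C=O)O2)cc1 | intermediate
20 | (2S)-2-(4-methoxyphenyl)-6-(3-methylbut-2-enyl)-7-(triisopropylsilyloxy)-2,3,4,4a-tetrahydro-5H-chromen-5-one (either configuration at C4a) | COc1ccc([C@@H]2CCC3C(=O)C(CC=C(C)C)=C(O[Si](C(C)C)(C(C)C)C(C)C)C=C3O2)cc1 | intermediate
21 | (2S)-2-(4-methoxyphenyl)-6-(3-methylbut-2-enyl)-7-(triisopropylsilyloxy)chroman-5-ol | COc1ccc([C@@H]2CCc3c(cc(O[Si](C(C)C)(C(C)C)C(C)C)c(CC=C(C)C)c3O)O2)cc1 | intermediate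
22 | (2S)-2-(4-methoxyphenyl)-6-(3-methylbut-2-enyl)chroman-5,7-diol | COc1ccc([C@@H]2CCc3c(cc(O)c(CC=C(C)C)c3O)O2)cc1 | intermediate
23 | (2S)-5,7-dimethoxy-2-(4-methoxyphenyl)-6-(3-methylbut-2-enyl)chroman | COc1ccc([C@@H]2CCc3c(cc(OC)c(CC=C(C)C)c3OC)O2)cc1 | target

Total step count: 10 (steps 1–6 to the diazo ketone, steps 7–8 to the siloxyalkyne, steps 9–10 common).
Longest linear sequence: 8 steps (1–6, 9, 10).

Steps most likely to fail

First, step 9. What may go wrong is inefficient Wolff migration or light-induced degradation of the electron-rich chromophores, acylation of the newly formed phenol by the ketene, and incomplete thermal opening of the cyclobutenone. The fallback gives up building ring A and uses an arene in which symmetry fixes the prenyl position; it sets out from prenyl bromide 12 and comes back to the route at target 23. 1,3-Dimethoxybenzene is lithiated between its methoxy groups (n-BuLi, THF, 0 °C to rt) and alkylated with 12 to give 1,3-dimethoxy-2-(3-methylbut-2-enyl)benzene F1. Sterically controlled C–H borylation ([Ir(OMe)(cod)]2, 4,4'-di-tert-butyl-2,2'-bipyridine, B2pin2) at the only unhindered position should give 2-[3,5-dimethoxy-4-(3-methylbut-2-enyl)phenyl]-4,4,5,5-tetramethyl-1,3,2-dioxaborolane F2, which is oxidised (NaBO3, THF/H2O) to 3,5-dimethoxy-4-(3-methylbut-2-enyl)phenol F3, whose two positions ortho to the hydroxyl are equivalent. Magnesium-mediated ortho-formylation (MgCl2, Et3N, paraformaldehyde, MeCN, reflux; Casnati–Skattebøl) gives 6-hydroxy-2,4-dimethoxy-3-(3-methylbut-2-enyl)benzaldehyde F4. Wittig olefination with 1-(4-methoxyphenyl)-2-(triphenylphosphoranylidene)ethanone (toluene, 90 °C) gives (E)-3-[6-hydroxy-2,4-dimethoxy-3-(3-methylbut-2-enyl)phenyl]-1-(4-methoxyphenyl)prop-2-en-1-one F5. Conjugate reduction with [(Ph3P)CuH]6 (toluene, rt), which spares the prenyl alkene, gives 3-[6-hydroxy-2,4-dimethoxy-3-(3-methylbut-2-enyl)phenyl]-1-(4-methoxyphenyl)propan-1-one F6. Transfer hydrogenation with RuCl[(R,R)-TsDPEN](p-cymene) in HCO2H/Et3N gives 2-[(3R)-3-hydroxy-3-(4-methoxyphenyl)propyl]-3,5-dimethoxy-4-(3-methylbut-2-enyl)phenol F7. Mitsunobu cyclisation (PPh3, DIAD, toluene, −20 °C) forms the O1–C2 bond with inversion and should give 23 with S configuration; the enantiomeric purity would have to be checked, because the p-methoxybenzylic centre can ionise.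

Second, step 5. What may go wrong is slow oxidative addition or decomposition of the ketene acetal phosphate, and unselective protonation of the bis(enol ether) 8 that opens the dihydropyran. The fallback sets out from 6 and comes back at 9 without any acid-labile diene. Aminocarbonylation of 6 (Pd(OAc)2, Xantphos, CO at 1 atm, MeNHOMe·HCl, Et3N, toluene, 80 °C) gives (2S)-N-methoxy-2-(4-methoxyphenyl)-N-methyl-3,4-dihydro-2H-pyran-6-carboxamide F8. Addition of MeMgBr (THF, 0 °C) then stops at the chelated adduct and should give methyl ketone 9 on work-up (Weinreb ketone synthesis).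

Third, step 8. What may go wrong is base-mediated isomerisation of the skipped enyne to an allene or conjugated enyne, incomplete oxygen transfer to the acetylide, and hydrolytic loss of the silyl ynol ether on purification. The fallback replaces the oxidation of an acetylide by alkylation of an alkoxyacetylide; it sets out from prenyl bromide 12 and comes back at target 23, and it also bypasses step 7. Chloroacetaldehyde dimethyl acetal is converted by LiNEt2 (3 equiv, THF, 0 °C) into lithium methoxyacetylide F9, which is alkylated with 12 (HMPA, −20 °C to rt) to give 1-methoxy-5-methylhex-4-en-1-yne F10. Used in place of 16 under the conditions of step 9 with 11, F10 should pass through vinylketene 17, 3-methoxy-4-[(2S)-2-(4-methoxyphenyl)-3,4-dihydro-2H-pyran-6-yl]-2-(3-methylbut-2-enyl)cyclobut-2-en-1-one F11, (3E)-3-methoxy-4-[(2S)-2-(4-methoxyphenyl)-3,4-dihydro-2H-pyran-6-yl]-2-(3-methylbut-2-enyl)buta-1,3-dien-1-one F12 and (2S)-7-methoxy-2-(4-methoxyphenyl)-6-(3-methylbut-2-enyl)-2,3,4,4a-tetrahydro-5H-chromen-5-one F13 to (2S)-7-methoxy-2-(4-methoxyphenyl)-6-(3-methylbut-2-enyl)chroman-5-ol F14, in which O7 already carries its methyl group. A single O-methylation of F14 (MeI, K2CO3, DMF, rt) then gives 23.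

Further compounds
F1 | step 9 | 1,3-dimethoxy-2-(3-methylbut-2-enyl)benzene | COc1cccc(OC)c1CC=C(C)C
F2 | step 9 | 2-[3,5-dimethoxy-4-(3-methylbut-2-enyl)phenyl]-4,4,5,5-tetramethyl-1,3,2-dioxaborolane | COc1cc(cc(OC)c1CC=C(C)C)B1OC(C)(C)C(C)(C)O1
F3 | step 9 | 3,5-dimethoxy-4-(3-methylbut-2-enyl)phenol | COc1cc(O)cc(OC)c1CC=C(C)C
F4 | step 9 | 6-hydroxy-2,4-dimethoxy-3-(3-methylbut-2-enyl)benzaldehyde | COc1cc(O)c(C=O)c(OC)c1CC=C(C)C
F5 | step 9 | (E)-3-[6-hydroxy-2,4-dimethoxy-3-(3-methylbut-2-enyl)phenyl]-1-(4-methoxyphenyl)prop-2-en-1-one | COc1ccc(cc1)C(=O)/C=C/c1c(O)cc(OC)c(CC=C(C)C)c1OC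
F6 | step 9 | 3-[6-hydroxy-2,4-dimethoxy-3-(3-methylbut-2-enyl)phenyl]-1-(4-methoxyphenyl)propan-1-one | COc1ccc(cc1)C(=O)CCc1c(O)cc(OC)c(CC=C(C)C)c1OC
F7 | step 9 | 2-[(3R)-3-hydroxy-3-(4-methoxyphenyl)propyl]-3,5-dimethoxy-4-(3-methylbut-2-enyl)phenol | COc1ccc(cc1)[C@H](O)CCc1c(O)cc(OC)c(CC=C(C)C)c1OC
F8 | step 5 | (2S)-N-methoxy-2-(4-methoxyphenyl)-N-methyl-3,4-dihydro-2H-pyran-6-carboxamide | COc1ccc([C@@H]2CCC=C(C(=O)N(C)OC)O2)cc1
F9 | step 8 | lithium methoxyacetylide | [Li+].[C-]#COC
F10 | step 8 | 1-methoxy-5-methylhex-4-en-1-yne | COC#CCC=C(C)C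
F11 | step 8 | 3-methoxy-4-[(2S)-2-(4-methoxyphenyl)-3,4-dihydro-2H-pyran-6-yl]-2-(3-methylbut-2-enyl)cyclobut-2-en-1-one | COc1ccc([C@@H]2CCC=C(C3C(=O)C(CC=C(C)C)=C3OC)O2)cc1
F12 | step 8 | (3E)-3-methoxy-4-[(2S)-2-(4-methoxyphenyl)-3,4-dihydro-2H-pyran-6-yl]-2-(3-methylbut-2-enyl)buta-1,3-dien-1-one | COc1ccc([C@@H]2CCC=C(/C=C(/OC)C(CC=C(C)C)=C=O)O2)cc1
F13 | step 8 | (2S)-7-methoxy-2-(4-methoxyphenyl)-6-(3-methylbut-2-enyl)-2,3,4,4a-tetrahydro-5H-chromen-5-one | COc1ccc([C@@H]2CCC3C(=O)C(CC=C(C)C)=C(OC)C=C3O2)cc1
F14 | step 8 | (2S)-7-methoxy-2-(4-methoxyphenyl)-6-(3-methylbut-2-enyl)chroman-5-ol | COc1ccc([C@@H]2CCc3c(cc(OC)c(CC=C(C)C)c3O)O2)cc1
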